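**Retrosynthetic overview**
- Target ⇐ one-pot global deprotection and Claisen–Schmidt condensation of a protected 3-substituted 2,4-dihydroxy-6-methoxyacetophenone with benzaldehyde.
- C-1–C-2 bond (sets C-1) ⇐ nickel-catalysed enantioselective decarboxylative radical alkenylation of a diarylacetic N-hydroxyphthalimide ester with an (E)-alkenyl bromide that already carries C-5.
- Diarylacetic acid ⇐ glyoxylic acid as C-1 plus a traceless CO2H: phenol + glyoxylic acid, then Friedel–Crafts alkylation of 2,4-dihydroxy-6-methoxyacetophenone (from anisole by C–H diborylation/oxidation and C-acetylation).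
- Alkenyl bromide ⇐ 4-iodophenol + allyl alcohol (Heck), asymmetric propargylation (sets C-5), hydrozirconation–bromination.
- Rings: all three benzene rings are bought; the only ring made is a benzofuranone lactone (step 4), reopened in step 5.

Target descriptors: C-1 (diaryl carbon) R, C-5 (carbinol) R, both alkenes E.
Assumption: the sense of induction of the nickel/bis(oxazoline) catalyst for a diarylmethyl radical is unknown; the ligand antipode is fixed after the first run (the C-1 epimers are diastereomers), and the route is written for the one that gives 1R.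

**Step 1**
Reactants: 1 anisole
Product: 3 5-methoxybenzene-1,3-diol, via 3,5-bis(pinacolboryl)anisole 2 (not isolated)
Conditions: [Ir(OMe)(cod)]2 (1.5 mol%), 4,4'-di-tert-butyl-2,2'-bipyridine (3 mol%), B2pin2 (1.2 equiv), THF, 80 °C; then Oxone (2KHSO5·KHSO4·K2SO4), acetone/H2O, 20 °C
Reagents that add atoms: bis(pinacolato)diboron, CC1(C)OB(OC1(C)C)B1OC(C)(C)C(C)(C)O1 (boron of 2); potassium peroxymonosulfate, [K+].[O-]S(=O)(=O)OO (phenolic oxygens of 3)
Why: Sterically controlled iridium-catalysed C–H borylation puts boron meta and then at the second mutually meta position, and one-pot ipso-oxidation of both C–B bonds gives the 1,3,5-pattern (the para mono-boronate, about a quarter, is removed after oxidation as 4-methoxyphenol).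

**Step 2**
Reactants: 3 5-methoxybenzene-1,3-diol; 4 acetic acid
Product: 5 1-(2,4-dihydroxy-6-methoxyphenyl)ethan-1-one
Conditions: AcOH (solvent), ZnCl2 (1.5 equiv), 130 °C; 1 M HCl work-up
Reagents that add atoms: none
Why: Nencki-type Friedel–Crafts C-acylation goes para to one hydroxyl and ortho to the other (as orcinol gives orcacetophenone), the chelated product resists a second acylation, and the minor 2,6-dihydroxy-4-methoxy isomer is removed by chromatography.

**Step 3**
Reactants: 6 phenol; 7 glyoxylic acid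
Product: 8 (±)-2-hydroxy-2-(4-hydroxyphenyl)acetic acid
Conditions: phenol (1.5 equiv), NaOH (2.2 equiv), H2O, 30 °C, 24 h; HCl to pH 1
Reagents that add atoms: none
Why: Base-mediated para-selective hydroxyalkylation of phenoxide by glyoxylate (the technical 4-hydroxymandelic acid process); the racemic centre is erased in step 4.

**Step 4**
Reactants: 5 1-(2,4-dihydroxy-6-methoxyphenyl)ethan-1-one; 8 (±)-2-hydroxy-2-(4-hydroxyphenyl)acetic acid
Product: 9 (±)-5-acetyl-4-hydroxy-3-(4-hydroxyphenyl)-6-methoxy-1-benzofuran-2(3H)-one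
Conditions: 5 (1.2 equiv), p-TsOH·H2O (0.3 equiv), 1,4-dioxane, 80 °C
Reagents that add atoms: none
Why: Acid ionises 8 to a para-quinone-methide-type cation that undergoes Friedel–Crafts alkylation at C-3 of 5 (ortho to both hydroxyls and para to OMe, whereas C-5 is para only to the chelated, weakly donating hydroxyl), and the unchelated 4-OH then closes the lactone.

**Step 5**
Reactants: 9 (±)-5-acetyl-4-hydroxy-3-(4-hydroxyphenyl)-6-methoxy-1-benzofuran-2(3H)-one
Product: 11 (±)-2-[3-acetyl-2,6-bis(acetyloxy)-4-methoxyphenyl]-2-[4-(acetyloxy)phenyl]acetic acid, via tetrasodium salt of the ring-opened acid 10 (not isolated)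
Conditions: 2 M NaOH (6 equiv), 0 → 20 °C, N2; then Ac2O (6 equiv), 0 °C, pH kept ≥ 9; cold 1 M HCl to pH 2; product taken up through NaHCO3
Reagents that add atoms: sodium hydroxide, [Na+].[OH-] (oxygen of the CO2H; sodium of 10); acetic anhydride, CC(=O)OC(C)=O (three O-acetyl groups)
Why: Saponification opens the aryl lactone and Chattaway (Schotten–Baumann) acetylation caps the three phenoxides faster than the carboxylate is activated, while any lactone that re-closes is reopened by excess hydroxide and the neutral remainder is separated by the bicarbonate extraction.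

**Step 6**
Reactants: 11 (±)-2-[3-acetyl-2,6-bis(acetyloxy)-4-methoxyphenyl]-2-[4-(acetyloxy)phenyl]acetic acid
Product: 12 (±)-1,3-dioxoisoindolin-2-yl 2-[3-acetyl-2,6-bis(acetyloxy)-4-methoxyphenyl]-2-[4-(acetyloxy)phenyl]acetate
Conditions: N-hydroxyphthalimide (1.1 equiv), N,N'-diisopropylcarbodiimide (1.1 equiv), DMAP (5 mol%), CH2Cl2, 0 → 20 °C
Reagents that add atoms: N-hydroxyphthalimide, O=C1c2ccccc2C(=O)N1O
Why: Steglich-type carbodiimide esterification gives the redox-active ester, and with no free phenol left lactonisation cannot compete.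

**Step 7**
Reactants: 13 4-iodophenol; 14 prop-2-en-1-ol
Product: 15 3-(4-hydroxyphenyl)propanal
Conditions: Pd(OAc)2 (2 mol%), n-Bu4NCl (1 equiv), NaHCO3 (2.5 equiv), DMF, 45 °C
Reagents that add atoms: none
Why: Jeffery–Heck arylation of allyl alcohol, in which β-hydride elimination toward the carbinol carbon gives the enol and hence the saturated aldehyde.

**Step 8**
Reactants: 15 3-(4-hydroxyphenyl)propanal
Product: 16 3-{4-[(tert-butyldimethylsilyl)oxy]phenyl}propanal
Conditions: TBSCl (1.1 equiv), imidazole (1.5 equiv), CH2Cl2, 0 → 20 °C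
Reagents that add atoms: tert-butyldimethylsilyl chloride, CC(C)(C)[Si](C)(C)Cl
Why: Phenol silylation removes the acidic proton for the borane and zirconium steps and is cleaved by hydroxide in step 12.

**Step 9**
Reactants: 16 3-{4-[(tert-butyldimethylsilyl)oxy]phenyl}propanal; 17 3-bromoprop-1-yne
Product: 21 (3R)-1-{4-[(tert-butyldimethylsilyl)oxy]phenyl}hex-5-yn-3-ol, via allenylmagnesium bromide 18 (not isolated), via B-allenyldiisopinocampheylborane 19 (not isolated), via homopropargyl borinate 20 (not isolated)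
Conditions: 17, Mg, HgCl2 (1 mol%), Et2O, 0 °C; (−)-Ipc2BOMe [from (+)-α-pinene], −78 → 20 °C; 16, −78 °C; ethanolamine, 20 °C
Reagents that add atoms: magnesium, [Mg] (in 18); (−)-B-methoxydiisopinocampheylborane, COB([C@@H]1C[C@@H]2C[C@H]([C@H]1C)C2(C)C)[C@@H]1C[C@@H]2C[C@H]([C@H]1C)C2(C)C (boron and terpene groups of 19 and 20)
Why: Brown asymmetric propargylation, in which the allenylborane transfers its propargyl group through a closed six-membered SE2' transition state to the Si face of the aldehyde (taken to be the same facial sense as the allyl reagent of this terpene series), setting the carbinol as R (later C-5).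

**Step 10**
Reactants: 21 (3R)-1-{4-[(tert-butyldimethylsilyl)oxy]phenyl}hex-5-yn-3-ol
Product: 23 (3R,5E)-6-bromo-1-{4-[(tert-butyldimethylsilyl)oxy]phenyl}hex-5-en-3-ol, via O-zirconated alkenylzirconocene 22 (not isolated)
Conditions: Cp2Zr(H)Cl (2.3 equiv), THF, 20 °C; N-bromosuccinimide (1.15 equiv), 0 °C; aq. NaHCO3
Reagents that add atoms: chloridohydridozirconocene Cp2Zr(H)Cl, [H][Zr](Cl)(C1C=CC=C1)C1C=CC=C1 (zirconium of 22); N-bromosuccinimide, O=C1CCC(=O)N1Br (bromine of 23)
Why: Hydrozirconation (the first equivalent is consumed by the hydroxyl) is syn and terminal, and bromination of the C–Zr bond proceeds with retention, giving the E-alkenyl bromide; the carbinol is untouched.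

**Step 11**
Reactants: 12 (±)-1,3-dioxoisoindolin-2-yl 2-[3-acetyl-2,6-bis(acetyloxy)-4-methoxyphenyl]-2-[4-(acetyloxy)phenyl]acetate; 23 (3R,5E)-6-bromo-1-{4-[(tert-butyldimethylsilyl)oxy]phenyl}hex-5-en-3-ol
Product: 26 4-acetyl-2-[(1R,2E,5R)-1-[4-(acetyloxy)phenyl]-7-{4-[(tert-butyldimethylsilyl)oxy]phenyl}-5-hydroxyhept-2-en-1-yl]-5-methoxy-1,3-phenylene diacetate, via TMS ether of the bromide 24 (not isolated), via TMS ether of the coupled product 25 (not isolated)
Conditions: 23 (1.3 equiv), N,O-bis(trimethylsilyl)acetamide (0.7 equiv), DMA, 20 °C; then 12, NiBr2·diglyme (10 mol%), (3aS,3a'S,8aR,8a'R)-2,2'-(cyclopropane-1,1-diyl)bis(3a,8a-dihydro-8H-indeno[1,2-d]oxazole) (12 mol%), NaI (0.5 equiv), TMSBr (1 equiv), tetrakis(dimethylamino)ethylene (TDAE, 1.5 equiv), −7 °C; citric acid, MeOH/H2O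
Reagents that add atoms: N,O-bis(trimethylsilyl)acetamide, CC(=N[Si](C)(C)C)O[Si](C)(C)C (trimethylsilyl group of 24 and 25 only)
Why: Proposed new method: zerovalent nickel adds oxidatively to the alkenyl bromide with retention of the E geometry, single-electron reduction of the redox-active ester releases CO2, phthalimide anion and a diarylmethyl radical, and capture of that radical by the chiral alkenylnickel (divalent to trivalent) followed by reductive elimination forms C-1–C-2 and sets C-1 under catalyst control, the ligand pocket distinguishing the coplanar 4-acetoxyphenyl from the twisted 2,6-disubstituted aryl that behaves like a bulky alkyl group; the closest known reaction type is the nickel/bis(oxazoline)-catalysed enantioselective reductive cross-coupling of N-hydroxyphthalimide esters of 2-arylalkanoic acids (and of secondary benzylic chlorides) with alkenyl bromides, here extended to a diarylacetic ester. C-5 is remote and unchanged, so the minor 1S epimer is a diastereomer and is removed by HPLC.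

**Step 12**
Reactants: 26 4-acetyl-2-[(1R,2E,5R)-1-[4-(acetyloxy)phenyl]-7-{4-[(tert-butyldimethylsilyl)oxy]phenyl}-5-hydroxyhept-2-en-1-yl]-5-methoxy-1,3-phenylene diacetate; 27 benzaldehyde
Product: 29 target, via deprotected methyl ketone 28 (not isolated)
Conditions: PhCHO (2 equiv), KOH (50% aq., 20 equiv), EtOH, 0 → 20 °C, N2, 48 h; cold 1 M HCl to pH 5; reversed-phase chromatography
Reagents that add atoms: none
Why: Hydroxide cleaves the three aryl acetates and the aryl silyl ether, and the methyl ketone enolate then undergoes Claisen–Schmidt aldol condensation with benzaldehyde to the E-enone (known for 2',4'-dihydroxy-6'-methoxyacetophenone itself); neither stereocentre is acidic enough to epimerise and the cold, mildly acidic quench avoids flavanone closure.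

**Compound list**
1 | anisole | COc1ccccc1 | starting material
2 | 2,2'-(5-methoxy-1,3-phenylene)bis(4,4,5,5-tetramethyl-1,3,2-dioxaborolane) | COc1cc(B2OC(C)(C)C(C)(C)O2)cc(B2OC(C)(C)C(C)(C)O2)c1 | intermediate
3 | 5-methoxybenzene-1,3-diol | COc1cc(O)cc(O)c1 | intermediate
4 | acetic acid | CC(=O)O | starting material
5 | 1-(2,4-dihydroxy-6-methoxyphenyl)ethan-1-one | CC(=O)c1c(O)cc(O)cc1OC | intermediate
6 | phenol | Oc1ccccc1 | starting material
7 | glyoxylic acid | O=CC(=O)O | starting material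
8 | (±)-2-hydroxy-2-(4-hydroxyphenyl)acetic acid | OC(C(=O)O)c1ccc(O)cc1 | intermediate
9 | (±)-5-acetyl-4-hydroxy-3-(4-hydroxyphenyl)-6-methoxy-1-benzofuran-2(3H)-one | CC(=O)c1c(OC)cc2OC(=O)C(c3ccc(O)cc3)c2c1O | intermediate
10 | tetrasodium (±)-2-(3-acetyl-4-methoxy-2,6-dioxidophenyl)-2-(4-oxidophenyl)acetate | CC(=O)c1c(OC)cc([O-])c(C(C(=O)[O-])c2ccc([O-])cc2)c1[O-].[Na+].[Na+].[Na+].[Na+] | intermediate
11 | (±)-2-[3-acetyl-2,6-bis(acetyloxy)-4-methoxyphenyl]-2-[4-(acetyloxy)phenyl]acetic acid | CC(=O)c1c(OC)cc(OC(C)=O)c(C(C(=O)O)c2ccc(OC(C)=O)cc2)c1OC(C)=O | intermediate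
12 | (±)-1,3-dioxoisoindolin-2-yl 2-[3-acetyl-2,6-bis(acetyloxy)-4-methoxyphenyl]-2-[4-(acetyloxy)phenyl]acetate | CC(=O)c1c(OC)cc(OC(C)=O)c(C(C(=O)ON2C(=O)c3ccccc3C2=O)c2ccc(OC(C)=O)cc2)c1OC(C)=O | intermediate
13 | 4-iodophenol | Oc1ccc(I)cc1 | starting material
14 | prop-2-en-1-ol (allyl alcohol) | C=CCO | starting material
15 | 3-(4-hydroxyphenyl)propanal | O=CCCc1ccc(O)cc1 | intermediate
16 | 3-{4-[(tert-butyldimethylsilyl)oxy]phenyl}propanal | O=CCCc1ccc(O[Si](C)(C)C(C)(C)C)cc1 | intermediate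
17 | 3-bromoprop-1-yne (propargyl bromide) | C#CCBr | starting material
18 | propa-1,2-dien-1-ylmagnesium bromide | C=C=C[Mg]Br | intermediate
19 | B-allenyldiisopinocampheylborane (isopinocampheyl groups from (+)-α-pinene) | C=C=CB([C@@H]1C[C@@H]2C[C@H]([C@H]1C)C2(C)C)[C@@H]1C[C@@H]2C[C@H]([C@H]1C)C2(C)C | intermediate
20 | (3R)-1-{4-[(tert-butyldimethylsilyl)oxy]phenyl}hex-5-yn-3-yl diisopinocampheylborinate | C#CC[C@H](OB([C@@H]1C[C@@H]2C[C@H]([C@H]1C)C2(C)C)[C@@H]1C[C@@H]2C[C@H]([C@H]1C)C2(C)C)CCc1ccc(O[Si](C)(C)C(C)(C)C)cc1 | intermediate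
21 | (3R)-1-{4-[(tert-butyldimethylsilyl)oxy]phenyl}hex-5-yn-3-ol | C#CC[C@H](O)CCc1ccc(O[Si](C)(C)C(C)(C)C)cc1 | intermediate
22 | (E)-alkenylzirconocene chloride of 21, hydroxyl as O–Zr(Cl)Cp2 (Cp drawn as σ-C5H5) | Cl[Zr](C1C=CC=C1)(C1C=CC=C1)/C=C/C[C@H](O[Zr](Cl)(C1C=CC=C1)C1C=CC=C1)CCc1ccc(O[Si](C)(C)C(C)(C)C)cc1 | intermediate
23 | (3R,5E)-6-bromo-1-{4-[(tert-butyldimethylsilyl)oxy]phenyl}hex-5-en-3-ol | Br/C=C/C[C@H](O)CCc1ccc(O[Si](C)(C)C(C)(C)C)cc1 | intermediate
24 | {[(3R,5E)-6-bromo-1-{4-[(tert-butyldimethylsilyl)oxy]phenyl}hex-5-en-3-yl]oxy}trimethylsilane | Br/C=C/C[C@H](O[Si](C)(C)C)CCc1ccc(O[Si](C)(C)C(C)(C)C)cc1 | intermediate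
25 | 5-O-trimethylsilyl ether of 26, (1R,2E,5R) | COc1cc(OC(C)=O)c([C@H](/C=C/C[C@H](O[Si](C)(C)C)CCc2ccc(O[Si](C)(C)C(C)(C)C)cc2)c2ccc(OC(C)=O)cc2)c(OC(C)=O)c1C(C)=O | intermediate
26 | 4-acetyl-2-[(1R,2E,5R)-1-[4-(acetyloxy)phenyl]-7-{4-[(tert-butyldimethylsilyl)oxy]phenyl}-5-hydroxyhept-2-en-1-yl]-5-methoxy-1,3-phenylene diacetate | COc1cc(OC(C)=O)c([C@H](/C=C/C[C@H](O)CCc2ccc(O[Si](C)(C)C(C)(C)C)cc2)c2ccc(OC(C)=O)cc2)c(OC(C)=O)c1C(C)=O | intermediate
27 | benzaldehyde | O=Cc1ccccc1 | starting material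
28 | 1-{2,4-dihydroxy-3-[(1R,2E,5R)-5-hydroxy-1,7-bis(4-hydroxyphenyl)hept-2-en-1-yl]-6-methoxyphenyl}ethan-1-one | COc1cc(O)c([C@H](/C=C/C[C@H](O)CCc2ccc(O)cc2)c2ccc(O)cc2)c(O)c1C(C)=O | intermediate
29 | (2E)-1-{2,4-dihydroxy-3-[(1R,2E,5R)-5-hydroxy-1,7-bis(4-hydroxyphenyl)hept-2-en-1-yl]-6-methoxyphenyl}-3-phenylprop-2-en-1-one | COc1cc(O)c([C@H](/C=C/C[C@H](O)CCc2ccc(O)cc2)c2ccc(O)cc2)c(O)c1C(=O)/C=C/c1ccccc1 | target

**Totals**
Total steps: 12. Longest linear sequence: 7 (steps 1, 2, 4, 5, 6, 11, 12); the alkenyl bromide branch is 4 steps (7–10) and step 3 is a one-step side branch.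

**Three steps most likely to fail**

Step 4 (site of alkylation, C-3 against C-5 of 5, and over-alkylation). The fallback sets out from 3 and returns at 9, fixing the site by lithiation instead of by arene electronics. Compound 3 is protected with MOMCl/iPr2NEt to 1-methoxy-3,5-bis(methoxymethoxy)benzene F1. n-BuLi lithiates F1 between the two MOM ethers (directed ortho-metalation), and ethyl glyoxylate gives (±)-ethyl 2-hydroxy-2-[4-methoxy-2,6-bis(methoxymethoxy)phenyl]acetate F2. p-TsOH in the presence of phenol 6 removes the MOM groups, arylates the benzylic cation para to the phenol hydroxyl and closes the lactone, giving (±)-4-hydroxy-3-(4-hydroxyphenyl)-6-methoxy-1-benzofuran-2(3H)-one F3. C-acetylation ortho to the free hydroxyl (acetic acid 4, ZnCl2) then gives 9.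

Step 5 (re-lactonisation competing with acetylation of the hindered, chelated phenoxide). The fallback sets out from 9 and returns at 11, going through an orthogonal ester. Lactone 9 is opened by alcoholysis in allyl alcohol 14 (Et3N, 40 °C) to (±)-prop-2-en-1-yl 2-(3-acetyl-2,6-dihydroxy-4-methoxyphenyl)-2-(4-hydroxyphenyl)acetate F4. This is acetylated at once (Ac2O, pyridine, DMAP) to (±)-prop-2-en-1-yl 2-[3-acetyl-2,6-bis(acetyloxy)-4-methoxyphenyl]-2-[4-(acetyloxy)phenyl]acetate F5. Pd(PPh3)4 with PhSiH3 removes the allyl ester under neutral conditions to give 11.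

Step 11 (capture of a hindered diarylmethyl radical by nickel, and the level and sense of enantio-induction). The fallback sets out from 12 and alkyne 21 (step 10 is skipped) and returns at 26. A photo-induced copper-catalysed enantioconvergent decarboxylative alkynylation (CuI, cinchona-derived N,N,P ligand, Cs2CO3, blue light) couples the same radical with the copper acetylide of 21. It gives 4-acetyl-2-[(1S,5R)-1-[4-(acetyloxy)phenyl]-7-{4-[(tert-butyldimethylsilyl)oxy]phenyl}-5-hydroxyhept-2-yn-1-yl]-5-methoxy-1,3-phenylene diacetate F6; the spatial arrangement at C-1 is that of 26, and the descriptor changes only because alkynyl outranks aryl. A trans-selective semi-hydrogenation ([Cp*RuCl]4, H2, CH2Cl2), assisted by the homopropargylic hydroxyl, then gives the E-alkene 26.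

**Further compounds**
F1 | step 4 | 1-methoxy-3,5-bis(methoxymethoxy)benzene | COCOc1cc(OC)cc(OCOC)c1
F2 | step 4 | (±)-ethyl 2-hydroxy-2-[4-methoxy-2,6-bis(methoxymethoxy)phenyl]acetate | CCOC(=O)C(O)c1c(OCOC)cc(OC)cc1OCOC
F3 | step 4 | (±)-4-hydroxy-3-(4-hydroxyphenyl)-6-methoxy-1-benzofuran-2(3H)-one | COc1cc(O)c2C(c3ccc(O)cc3)C(=O)Oc2c1
F4 | step 5 | (±)-prop-2-en-1-yl 2-(3-acetyl-2,6-dihydroxy-4-methoxyphenyl)-2-(4-hydroxyphenyl)acetate | C=CCOC(=O)C(c1ccc(O)cc1)c1c(O)cc(OC)c(C(C)=O)c1O
F5 | step 5 | (±)-prop-2-en-1-yl 2-[3-acetyl-2,6-bis(acetyloxy)-4-methoxyphenyl]-2-[4-(acetyloxy)phenyl]acetate | C=CCOC(=O)C(c1ccc(OC(C)=O)cc1)c1c(OC(C)=O)cc(OC)c(C(C)=O)c1OC(C)=O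
F6 | step 11 | 4-acetyl-2-[(1S,5R)-1-[4-(acetyloxy)phenyl]-7-{4-[(tert-butyldimethylsilyl)oxy]phenyl}-5-hydroxyhept-2-yn-1-yl]-5-methoxy-1,3-phenylene diacetate | COc1cc(OC(C)=O)c([C@H](C#CC[C@H](O)CCc2ccc(O[Si](C)(C)C(C)(C)C)cc2)c2ccc(OC(C)=O)cc2)c(OC(C)=O)c1C(C)=O
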